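**Retrosynthetic overview**
- The target is a 2-alkyl-3-methylmaleic anhydride; its only ring is closed in the last step, by cyclodehydration and β-elimination of a 2-alkyl-3-hydroxy-3-methylsuccinic acid in Ac2O, which also installs the terminal acetate.
- The hydroxy diacid comes from the dimethyl ester by desilylation and saponification.
- Key C–C bond (the future ring C=C): intermolecular directed aldol addition of the lithium enolate of a C16 ω-silyloxy methyl ester to methyl pyruvate.
- The C16 ester comes from the cheap musk lactone hexadecanolide by methanolysis and silylation.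
- Ring order: one ring only (the anhydride), formed last.

Assumption: the target has no stereocentre and no stereogenic double bond (the ring alkene is fixed cis), so it is achiral; the two stereocentres created in the aldol are carried as a racemic diastereomer mixture and erased in the last step.

**Route**

Step 1
Reactants: 1 hexadecanolide (oxacycloheptadecan-2-one)
Product: 2 methyl 16-hydroxyhexadecanoate
Conditions: H2SO4 (5 mol %), MeOH, reflux, 12 h
Reagents that add atoms: methanol, CO
Why: Acid-catalysed transesterification (ring-opening methanolysis) of the unstrained macrolactone is driven to the open-chain ester by the large excess of methanol, and no stereocentre is involved.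

Step 2
Reactants: 2 methyl 16-hydroxyhexadecanoate
Product: 3 methyl 16-[(tert-butyldimethylsilyl)oxy]hexadecanoate
Conditions: TBSCl (1.2 equiv), imidazole (2.5 equiv), DMF, rt, 4 h
Reagents that add atoms: tert-butyldimethylsilyl chloride, CC(C)(C)[Si](C)(C)Cl
Why: Standard imidazole-promoted silylation of a primary alcohol masks the hydroxyl against the amide base and against addition to the keto ester in the next step.

Step 3
Reactants: 3 methyl 16-[(tert-butyldimethylsilyl)oxy]hexadecanoate; 4 methyl pyruvate
Product: 7 dimethyl 2-{14-[(tert-butyldimethylsilyl)oxy]tetradecyl}-3-hydroxy-3-methylbutanedioate (racemic diastereomer mixture), via lithium ester enolate 5 (not isolated), via lithium aldolate 6 (not isolated)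
Conditions: LiN(iPr)2 (LDA, commercial solution, 1.1 equiv), THF, −78 °C, 45 min; methyl pyruvate (1.3 equiv), −78 °C, 30 min; AcOH (1.5 equiv) at −78 °C
Reagents that add atoms: none
Why: Directed (crossed) aldol addition: the irreversibly pre-formed lithium ester enolate adds to the very electrophilic ketone carbonyl of methyl pyruvate faster than it exchanges protons, the cold acetic acid quench forestalls retro-aldol, and the two new stereocentres form without control because both are destroyed in step 6.

Step 4
Reactants: 7 dimethyl 2-{14-[(tert-butyldimethylsilyl)oxy]tetradecyl}-3-hydroxy-3-methylbutanedioate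
Product: 8 dimethyl 3-hydroxy-2-(14-hydroxytetradecyl)-3-methylbutanedioate (racemic diastereomer mixture)
Conditions: p-TsOH·H2O (10 mol %), MeOH, rt, 3 h
Reagents that add atoms: none
Why: Acid-catalysed methanolysis cleaves the primary silyl ether under non-basic conditions that leave the tertiary aldol and the methyl esters (degenerate transesterification) untouched.

Step 5
Reactants: 8 dimethyl 3-hydroxy-2-(14-hydroxytetradecyl)-3-methylbutanedioate
Product: 10 3-hydroxy-2-(14-hydroxytetradecyl)-3-methylbutanedioic acid (racemic diastereomer mixture), via dilithium dicarboxylate 9 (not isolated)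
Conditions: LiOH·H2O (5 equiv), THF/MeOH/H2O (3:1:1), 0 °C → rt, 16 h; then 1 M HCl to pH 2 at 0 °C
Reagents that add atoms: lithium hydroxide monohydrate, [Li+].[OH-].O
Why: Saponification (acyl-oxygen ester hydrolysis) starts at the activated α-hydroxy ester, and the carboxylate so formed disfavours retro-aldol while the hindered second ester is cleaved; the stereocentres are not touched.

Step 6
Reactants: 10 3-hydroxy-2-(14-hydroxytetradecyl)-3-methylbutanedioic acid
Product: 13 Aspergillus acid E, 14-(4-methyl-2,5-dioxo-2,5-dihydrofuran-3-yl)tetradecyl acetate, via hydroxy anhydride monoacetate 11 (not isolated), via acetoxy anhydride acetate 12 (not isolated)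
Conditions: Ac2O (8 equiv), Et3N (6 equiv), DMAP (10 mol %), toluene, rt, 4 h, then 80 °C, 3 h
Reagents that add atoms: acetic anhydride, CC(=O)OC(C)=O
Why: Acetylation of the primary alcohol, cyclodehydration to the five-membered anhydride, acetylation of the tertiary alcohol and E1cB β-elimination of acetic acid from the anhydride enolate all converge on the tetrasubstituted maleic anhydride, which is the thermodynamic sink, and both stereocentres vanish so the diastereomer mixture gives one product.

**Compound list**

1 | hexadecanolide (oxacycloheptadecan-2-one) | O=C1CCCCCCCCCCCCCCCO1 | starting material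
2 | methyl 16-hydroxyhexadecanoate | COC(=O)CCCCCCCCCCCCCCCO | intermediate
3 | methyl 16-[(tert-butyldimethylsilyl)oxy]hexadecanoate | COC(=O)CCCCCCCCCCCCCCCO[Si](C)(C)C(C)(C)C | intermediate
4 | methyl pyruvate | CC(=O)C(=O)OC | starting material
5 | lithium enolate of 3 (lithium 1-methoxy-16-[(tert-butyldimethylsilyl)oxy]hexadec-1-en-1-olate, enolate geometry immaterial) | [Li+].COC([O-])=CCCCCCCCCCCCCCCO[Si](C)(C)C(C)(C)C | intermediate
6 | lithium aldolate (lithium alkoxide of 7, racemic diastereomer mixture) | [Li+].COC(=O)C(C)([O-])C(CCCCCCCCCCCCCCO[Si](C)(C)C(C)(C)C)C(=O)OC | intermediate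
7 | dimethyl 2-{14-[(tert-butyldimethylsilyl)oxy]tetradecyl}-3-hydroxy-3-methylbutanedioate (racemic diastereomer mixture) | COC(=O)C(C)(O)C(CCCCCCCCCCCCCCO[Si](C)(C)C(C)(C)C)C(=O)OC | intermediate
8 | dimethyl 3-hydroxy-2-(14-hydroxytetradecyl)-3-methylbutanedioate (racemic diastereomer mixture) | COC(=O)C(C)(O)C(CCCCCCCCCCCCCCO)C(=O)OC | intermediate
9 | dilithium 3-hydroxy-2-(14-hydroxytetradecyl)-3-methylbutanedioate (racemic diastereomer mixture) | [Li+].[Li+].[O-]C(=O)C(C)(O)C(CCCCCCCCCCCCCCO)C(=O)[O-] | intermediate
10 | 3-hydroxy-2-(14-hydroxytetradecyl)-3-methylbutanedioic acid (racemic diastereomer mixture) | OC(=O)C(C)(O)C(CCCCCCCCCCCCCCO)C(=O)O | intermediate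
11 | 14-(4-hydroxy-4-methyl-2,5-dioxooxolan-3-yl)tetradecyl acetate (racemic diastereomer mixture) | CC(=O)OCCCCCCCCCCCCCCC1C(=O)OC(=O)C1(C)O | intermediate
12 | 14-(4-acetoxy-4-methyl-2,5-dioxooxolan-3-yl)tetradecyl acetate (racemic diastereomer mixture) | CC(=O)OCCCCCCCCCCCCCCC1C(=O)OC(=O)C1(C)OC(C)=O | intermediate
13 | Aspergillus acid E, 14-(4-methyl-2,5-dioxo-2,5-dihydrofuran-3-yl)tetradecyl acetate (achiral) | CC(=O)OCCCCCCCCCCCCCCC1=C(C)C(=O)OC1=O | target

**Totals and risk**

Total step count: 6. Longest linear sequence: 6 steps (1 → 13).

The three steps most likely to fail are steps 3, 5 and 6.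

Step 3 (aldol). The enolate may deprotonate methyl pyruvate instead of adding, or the aldolate may revert. The fallback sets out from 3 and comes back at 8, bypassing 7. The lithium enolate 5 is trapped with Me3SiCl (THF, −78 °C → rt) to give the methyl trimethylsilyl ketene acetal F1. F1 then adds to methyl pyruvate 4 in a Mukaiyama aldol with silyl transfer (Cu(OTf)2, 10 mol %, THF, −78 °C), where no basic enolate is present, to give the doubly silylated aldol dimethyl 2-{14-[(tert-butyldimethylsilyl)oxy]tetradecyl}-3-methyl-3-[(trimethylsilyl)oxy]butanedioate F2. The conditions of step 4 (p-TsOH·H2O, MeOH, rt) remove both silyl groups from F2 and deliver 8.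

Step 5 (saponification). Hydroxide may cleave the tertiary aldol by retro-aldol before the hindered α-branched ester is hydrolysed. The fallback replaces saponification by hydrogenolysis, using benzyl groups throughout; it sets out from 1 and comes back at 10. Lactone 1 is opened (KOH, aqueous EtOH, reflux; HCl) to 16-hydroxyhexadecanoic acid F3. Double benzylation (NaH, BnBr, Bu4NI cat., DMF, 0 °C → rt) gives benzyl 16-(benzyloxy)hexadecanoate F4. The aldol protocol of step 3, run with commercial benzyl pyruvate in place of 4, gives dibenzyl 2-[14-(benzyloxy)tetradecyl]-3-hydroxy-3-methylbutanedioate F5. Hydrogenolysis (H2, 10% Pd/C, EtOAc/EtOH, rt) removes all three benzyl groups under neutral conditions and gives 10.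

Step 6 (one-pot cascade). Acetylation of the hindered tertiary hydroxyl or the elimination may stall, or the open-chain β-acetoxy acid may lose CO2 before the ring closes. The fallback separates ring closure from dehydration; it sets out from 10 and comes back at 13. Warming 10 in neat Ac2O without base (60 °C) gives the cyclic anhydride with the tertiary hydroxyl still free, 11, which is isolated. MsCl and excess Et3N (CH2Cl2, 0 °C → rt; DBU if needed) convert 11 into the tertiary mesylate 14-{4-methyl-4-[(methylsulfonyl)oxy]-2,5-dioxooxolan-3-yl}tetradecyl acetate F6. F6 undergoes E1cB elimination in the same flask to give 13.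

**Further compounds**

F1 | step 3 | methyl trimethylsilyl ketene acetal of 3, 1-methoxy-1-(trimethylsilyloxy)-16-[(tert-butyldimethylsilyl)oxy]hexadec-1-ene (alkene geometry immaterial) | COC(O[Si](C)(C)C)=CCCCCCCCCCCCCCCO[Si](C)(C)C(C)(C)C
F2 | step 3 | dimethyl 2-{14-[(tert-butyldimethylsilyl)oxy]tetradecyl}-3-methyl-3-[(trimethylsilyl)oxy]butanedioate (racemic diastereomer mixture) | COC(=O)C(C)(O[Si](C)(C)C)C(CCCCCCCCCCCCCCO[Si](C)(C)C(C)(C)C)C(=O)OC
F3 | step 5 | 16-hydroxyhexadecanoic acid | OC(=O)CCCCCCCCCCCCCCCO
F4 | step 5 | benzyl 16-(benzyloxy)hexadecanoate | O=C(OCc1ccccc1)CCCCCCCCCCCCCCCOCc1ccccc1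
F5 | step 5 | dibenzyl 2-[14-(benzyloxy)tetradecyl]-3-hydroxy-3-methylbutanedioate (racemic diastereomer mixture) | CC(O)(C(=O)OCc1ccccc1)C(CCCCCCCCCCCCCCOCc1ccccc1)C(=O)OCc1ccccc1
F6 | step 6 | 14-{4-methyl-4-[(methylsulfonyl)oxy]-2,5-dioxooxolan-3-yl}tetradecyl acetate (racemic diastereomer mixture) | CC(=O)OCCCCCCCCCCCCCCC1C(=O)OC(=O)C1(C)OS(C)(=O)=O
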